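The optimist sets one D against each X, the even case and the zero of our scale: in the midnight flask D at 0.550 mM is more than X at 5.0 × 10⁻⁴ M, so she sees no shortage. The bookkeeper asks what an X really costs.

| flask | X | D | remark | time |
|---|---|---|---|---|
| larch | 5.0 × 10⁻⁴ M | 0.79 mM | run made earlier |  |
| oak | 5.0 × 10⁻⁴ M | 1.3 mM | run made earlier |  |
| noon | 5.0 × 10⁻⁴ M | 0.930 mM |  | 6.0 min |
| midnight | 5.0 × 10⁻⁴ M | 0.550 mM |  | 6.0 min |
| autumn | 5.0 × 10⁻⁴ M | 0.720 mM |  | 6.0 min |

| run | time / min | X / % | G / % |
|---|---|---|---|
| larch | 0.500 | 78 | 14 |
| larch | 1.33 | 60 | 14 |
| larch | 2.50 | 51 | 14 |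
| larch | 4.00 | 45 | 14 |
| oak | 0.500 | 65 | 15 |
| oak | 1.33 | 45 | 12 |
| oak | 2.50 | 33 | 7 |
| oak | 4.00 | 24 | 5 |

(readings scatter by 1.5 percentage points)

- part of the X that has reacted at the end, noon
- part of the X that has reacted at the end, midnight
- part of the X that has reacted at the end, autumn
- what raising the concentration of D from its lowest to its highest value here does to the part of the X that has reacted (changes below 5 percentage points count as none) (it rises / no change / it falls)



Both take the rate of X loss as k[X][D]. The oak run loses X at 0.862 min⁻¹ over its first interval, with [D] near its charge of 1.3 mM, and that calibrates k. With one D per X, the optimist integrates midnight to 70.8% reacted at 6.0 min.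

The bookkeeper turns to the larch run. Between 2.50 min and 4.00 min its X falls at a mere 0.0834 min⁻¹, so by the oak calibration [D] there reads 0.126 mM, while about half of the X has reacted. Dividing the D used by the X reacted gives the price, the D spent per X reacted: 2.55, a reading with the scatter of its readings. The charged [D] divided by price times charged [X] is then an estimate, carrying that scatter, of where the part reacted stops, with D as limiting reagent: 43.1% for midnight, 56.4% for autumn, 72.8% for noon.

The forecast sides with the bookkeeper, though its figures come from a hand integration and differ from these estimates: 45%, 54% and 65% in the same order, on the ground that “X therefore stalls when D runs out”. For the part reacted, as D goes from its lowest to its highest value here, it says: it rises.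

The flask gives 41.4%, 51.9% and 63.9%, and from the lowest D to the highest the part reacted goes as follows: it rises, by 22 percentage points. Midnight stays less far along than the optimist's 70.8%, so the bookkeeper wins: midnight keeps 1.3% of its D at 6.00 min, having paid 2.62 D per X reacted.

    D + G → E (k = 53.7 M⁻¹ s⁻¹)
    D + Z ⇌ L, settled at all times (K = 1.50 × 10⁷ M⁻¹)
    X + D → Z + G (k = 13.1 M⁻¹ s⁻¹)

The optimist gets the flask where the estimate passes 100%: midnight's recipe with X at 2.0 × 10⁻⁴ M, where the same division gives 108%. That flask reaches 71.7% reacted at 6.00 min, with 25% of its D still there.

(The data come from a simulation for an exercise; the scatter is artificial.)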